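Ring C of the target, the hydroxy-p-quinone C8–C9–C11–C12–C13–C14 (abietane numbering), is disconnected at C9–C11 and C8–C14. The contiguous O/O/alkyl/O carbons C11–C14 map onto the four-membered ring of a squaric ester, and C8=C9 is the enone alkene of ring B. In the key step a 4-(cyclohexenyl)-4-silyloxycyclobutenone ring-expands thermally (Moore rearrangement): 4π opening gives a dienylketene whose 6π electrocyclisation bonds ketene carbon C11 to C9 and delivers the fully substituted hydroquinone of ring C in one operation. The precursor is assembled from di-tert-butyl squarate, a ring B alkenylmagnesium reagent made by catalytic desymmetrisation of a cyclohexadienone, and isopropylmagnesium chloride.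

Key step: step 9

Remark on the chemistry: atom numbers follow abietane numbering (ring B = C5, C6, C7, C8, C9, C10; ring C = C8, C9, C11, C12, C13, C14; C1–C3 = propanoate arm on C10; C20 = methyl on C10). The target is taken as drawn, (5S,10S), with the isopropenyl group cis to C20 and trans to the propanoate arm. The CIP descriptor at C10 changes with the substituent on C8 although the geometry does not.

Step 1
Reactants: 1 propanal; 2 methyl acrylate
Product: 4 methyl 4-methyl-5-oxopentanoate (racemic), via (E)-1-(prop-1-en-1-yl)pyrrolidine 3 (not isolated)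
Conditions: pyrrolidine, K2CO3, 0 °C; then 2, MeCN, 0 °C → reflux; then AcOH, H2O
Reagents that add atoms: water, O
Why: Stork enamine Michael addition, in which the pyrrolidine enamine of propanal adds once to the acrylate and aqueous acid returns the aldehyde; the new stereocentre is racemic and loses its meaning in step 3.

Step 2
Reactants: 4 methyl 4-methyl-5-oxopentanoate; 5 but-3-en-2-one
Product: 7 methyl 3-(1-methyl-4-oxocyclohex-2-en-1-yl)propanoate (racemic), via methyl 4-formyl-4-methyl-7-oxooctanoate 6 (not isolated)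
Conditions: H2SO4 (cat.), toluene, 45 °C then reflux, Dean–Stark
Reagents that add atoms: none
Why: acid-catalysed Robinson annulation, in which the α-branched aldehyde adds through its enol to the enone and the 1,5-keto aldehyde closes by aldol condensation to the 4,4-disubstituted cyclohexenone; the quaternary centre is racemic and becomes prochiral in step 3.

Step 3
Reactants: 7 methyl 3-(1-methyl-4-oxocyclohex-2-en-1-yl)propanoate
Product: 8 methyl 3-(1-methyl-4-oxocyclohexa-2,5-dien-1-yl)propanoate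
Conditions: DDQ, 1,4-dioxane, reflux
Reagents that add atoms: none
Why: DDQ dehydrogenation across C5–C6 through the dienol (hydride abstraction), with aromatisation blocked by the quaternary carbon, should give the achiral cross-conjugated dienone with two enantiotopic enone arms.

Step 4
Reactants: 8 methyl 3-(1-methyl-4-oxocyclohexa-2,5-dien-1-yl)propanoate; 9 4,4,5,5-tetramethyl-2-(prop-1-en-2-yl)-1,3,2-dioxaborolane
Product: 10 methyl 3-[(1R,6S)-1-methyl-4-oxo-6-(prop-1-en-2-yl)cyclohex-2-en-1-yl]propanoate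
Conditions: [Rh(OH)(cod)]2 (2.5 mol %), (S)-BINAP (6 mol %), 1,4-dioxane/H2O (10:1), 50 °C
Reagents that add atoms: none
Why: Hayashi–Miyaura conjugate addition with monovalent rhodium used as a desymmetrisation, in which the (S)-BINAP complex fixes the configuration at C5 (same facial sense as with cyclohex-2-enone) and the alkenyl group should enter anti to the larger propanoate arm, on the methyl face, which selects the enantiotopic alkene and so sets C10; only a modest preference is expected here, and the minor C10 epimer is to be removed by chromatography.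

Step 5
Reactants: 10 methyl 3-[(1R,6S)-1-methyl-4-oxo-6-(prop-1-en-2-yl)cyclohex-2-en-1-yl]propanoate
Product: 11 methyl 3-[(1S,6S)-3-iodo-1-methyl-4-oxo-6-(prop-1-en-2-yl)cyclohex-2-en-1-yl]propanoate
Conditions: I2, pyridine, CH2Cl2, 0 °C → rt
Reagents that add atoms: iodine, II
Why: α-iodination of the enone at C8 by the pyridine/iodine addition–elimination sequence (Baylis–Hillman-type activation), which leaves the isolated isopropenyl group, the ester and both stereocentres untouched.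

Step 6
Reactants: 11 methyl 3-[(1S,6S)-3-iodo-1-methyl-4-oxo-6-(prop-1-en-2-yl)cyclohex-2-en-1-yl]propanoate
Product: 12 methyl 3-[(8S,9S)-6-iodo-8-methyl-9-(prop-1-en-2-yl)-1,4-dioxaspiro[4.5]dec-6-en-8-yl]propanoate
Conditions: Me3SiOCH2CH2OSiMe3, Me3SiOTf (5 mol %), CH2Cl2, −78 → −20 °C
Reagents that add atoms: 1,2-bis(trimethylsilyloxy)ethane, C[Si](C)(C)OCCO[Si](C)(C)C
Why: silyl-triflate-catalysed ketalisation (Noyori conditions) protects the C7 ketone at low temperature without transesterifying the methyl ester, and the α-iodo substituent keeps the alkene at C8=C9.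

Step 7
Reactants: 12 methyl 3-[(8S,9S)-6-iodo-8-methyl-9-(prop-1-en-2-yl)-1,4-dioxaspiro[4.5]dec-6-en-8-yl]propanoate; 13 3,4-di-tert-butoxycyclobut-3-ene-1,2-dione (di-tert-butyl squarate)
Product: 16 methyl 3-[(8R,9S)-6-[2,3-di-tert-butoxy-4-oxo-1-(trimethylsilyloxy)cyclobut-2-en-1-yl]-8-methyl-9-(prop-1-en-2-yl)-1,4-dioxaspiro[4.5]dec-6-en-8-yl]propanoate (epimers at the carbinol carbon C14), via alkenylmagnesium chloride 14 (not isolated), via 4-hydroxycyclobutenone adduct 15 (not isolated)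
Conditions: i-PrMgCl·LiCl, THF, −40 → −20 °C; then 13, −78 °C; then Me3SiCl, imidazole, −78 → 0 °C
Reagents that add atoms: chlorotrimethylsilane, C[Si](C)(C)Cl
Why: iodine–magnesium exchange gives an ester-tolerant alkenylmagnesium reagent at C8 (attack on its own ester would need a bridgehead alkene), which adds 1,2 to one of the two equivalent squarate carbonyls to form C8–C14, and in-situ silylation blocks the new tertiary alkoxide; C14 forms as an epimer mixture that converges in step 9.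

Step 8
Reactants: 16 methyl 3-[(8R,9S)-6-[2,3-di-tert-butoxy-4-oxo-1-(trimethylsilyloxy)cyclobut-2-en-1-yl]-8-methyl-9-(prop-1-en-2-yl)-1,4-dioxaspiro[4.5]dec-6-en-8-yl]propanoate
Product: 18 methyl 3-[(8R,9S)-6-[3-tert-butoxy-4-oxo-2-(propan-2-yl)-1-(trimethylsilyloxy)cyclobut-2-en-1-yl]-8-methyl-9-(prop-1-en-2-yl)-1,4-dioxaspiro[4.5]dec-6-en-8-yl]propanoate (epimers at C14), via cyclobutenol 1,2-adduct 17 (not isolated)
Conditions: i-PrMgCl, CeCl3, THF, −78 °C; then (CF3CO)2O, pyridine, −78 °C; aq. NaHCO3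
Reagents that add atoms: isopropylmagnesium chloride, CC(C)[Mg]Cl
Why: organocerium 1,2-addition to the remaining cyclobutenone carbonyl (ketone faster than methyl ester at −78 °C, cerium suppressing β-hydride reduction), then trifluoroacetylation and ionisation of the only free alkoxide with loss of the tert-butyl cation from the vinylogous position, is a Stork–Danheiser-type 1,3-carbonyl transposition that places isopropyl on C13 next to C14 and the carbonyl C11 next to C12–Ot-Bu.

Step 9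
Reactants: 18 methyl 3-[(8R,9S)-6-[3-tert-butoxy-4-oxo-2-(propan-2-yl)-1-(trimethylsilyloxy)cyclobut-2-en-1-yl]-8-methyl-9-(prop-1-en-2-yl)-1,4-dioxaspiro[4.5]dec-6-en-8-yl]propanoate
Product: 21 methyl 3-[(1'S,2'S)-7'-tert-butoxy-8'-hydroxy-1'-methyl-6'-(propan-2-yl)-2'-(prop-1-en-2-yl)-5'-(trimethylsilyloxy)-2',3'-dihydro-1'H-spiro[1,3-dioxolane-2,4'-naphthalen]-1'-yl]propanoate, via dienylketene 19 (not isolated), via cyclohexa-2,4-dienone 20 (not isolated)
Conditions: degassed toluene (0.01 M), 110 °C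
Reagents that add atoms: none
Why: Thermal conrotatory 4π ring opening of the cyclobutenone cleaves C11–C14 to dienylketene 19, whose 6π electrocyclisation joins the ketene carbon C11 to C9, and enolisation of dienone 20 (loss of the C9 hydrogen) aromatises ring C to the hydroquinone monosilyl ether. The closest known reaction type is the Moore rearrangement of squarate-derived 4-alkenyl-4-hydroxy (or silyloxy) cyclobutenones to hydroquinones and quinones. Ring C is closed in a disrotatory 6π electrocyclic mode across C11=C12–C13=C14–C8=C9. No stereocentre is created: C9 is sp3 only transiently, both C14 epimers converge, and C5 and the quaternary C10 are spectators. The step needs the alkenyl group to rotate inward on ring opening, which the donor silyloxy group secures by its preference for outward rotation, while the regiochemistry (C12–O next to C11, isopropyl next to C14) is already fixed in 18 by the order of the two additions. High dilution and exclusion of oxygen should suppress ketene dimerisation and premature oxidation.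

Step 10
Reactants: 21 methyl 3-[(1'S,2'S)-7'-tert-butoxy-8'-hydroxy-1'-methyl-6'-(propan-2-yl)-2'-(prop-1-en-2-yl)-5'-(trimethylsilyloxy)-2',3'-dihydro-1'H-spiro[1,3-dioxolane-2,4'-naphthalen]-1'-yl]propanoate
Product: 24 methyl 3-[(1S,2S)-7-hydroxy-1-methyl-4,5,8-trioxo-6-(propan-2-yl)-2-(prop-1-en-2-yl)-1,2,3,4,5,8-hexahydronaphthalen-1-yl]propanoate (target), via keto hydroquinone 22 (not isolated), via tert-butoxyquinone 23 (not isolated)
Conditions: 2 M aq. HCl, THF, 23 → 40 °C; then FeCl3·6H2O (2.2 equiv), 0 °C → rt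
Reagents that add atoms: water, O
Why: dilute acid removes the silyl ether and hydrolyses the dioxolane at the electron-rich hydroquinone stage, trivalent iron oxidises the hydroquinone to the quinone, and the tert-butyl vinylogous ester then ionises to the hydroxyquinone; the methyl ester, the isopropenyl group and both stereocentres (C5 is not α to a carbonyl, C10 is quaternary) should be untouched.

Compound list
1 | propanal | CCC=O | starting material
2 | methyl acrylate | C=CC(=O)OC | starting material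
3 | (E)-1-(prop-1-en-1-yl)pyrrolidine | C/C=C/N1CCCC1 | intermediate
4 | methyl 4-methyl-5-oxopentanoate (racemic) | CC(C=O)CCC(=O)OC | intermediate
5 | but-3-en-2-one | CC(=O)C=C | starting material
6 | methyl 4-formyl-4-methyl-7-oxooctanoate (racemic) | COC(=O)CCC(C)(C=O)CCC(C)=O | intermediate
7 | methyl 3-(1-methyl-4-oxocyclohex-2-en-1-yl)propanoate (racemic) | COC(=O)CCC1(C)C=CC(=O)CC1 | intermediate
8 | methyl 3-(1-methyl-4-oxocyclohexa-2,5-dien-1-yl)propanoate | COC(=O)CCC1(C)C=CC(=O)C=C1 | intermediate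
9 | 4,4,5,5-tetramethyl-2-(prop-1-en-2-yl)-1,3,2-dioxaborolane | C=C(C)B1OC(C)(C)C(C)(C)O1 | starting material
10 | methyl 3-[(1R,6S)-1-methyl-4-oxo-6-(prop-1-en-2-yl)cyclohex-2-en-1-yl]propanoate | C=C(C)[C@@H]1CC(=O)C=C[C@@]1(C)CCC(=O)OC | intermediate
11 | methyl 3-[(1S,6S)-3-iodo-1-methyl-4-oxo-6-(prop-1-en-2-yl)cyclohex-2-en-1-yl]propanoate | C=C(C)[C@@H]1CC(=O)C(I)=C[C@@]1(C)CCC(=O)OC | intermediate
12 | methyl 3-[(8S,9S)-6-iodo-8-methyl-9-(prop-1-en-2-yl)-1,4-dioxaspiro[4.5]dec-6-en-8-yl]propanoate | C=C(C)[C@@H]1CC2(OCCO2)C(I)=C[C@@]1(C)CCC(=O)OC | intermediate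
13 | 3,4-di-tert-butoxycyclobut-3-ene-1,2-dione | CC(C)(C)OC1=C(OC(C)(C)C)C(=O)C1=O | starting material
14 | chlorido[(8S,9S)-8-(3-methoxy-3-oxopropyl)-8-methyl-9-(prop-1-en-2-yl)-1,4-dioxaspiro[4.5]dec-6-en-6-yl]magnesium (LiCl complex) | C=C(C)[C@@H]1CC2(OCCO2)C([Mg]Cl)=C[C@@]1(C)CCC(=O)OC | intermediate
15 | methyl 3-[(8R,9S)-6-(2,3-di-tert-butoxy-1-hydroxy-4-oxocyclobut-2-en-1-yl)-8-methyl-9-(prop-1-en-2-yl)-1,4-dioxaspiro[4.5]dec-6-en-8-yl]propanoate (present as its magnesium alkoxide; C14 epimers) | C=C(C)[C@@H]1CC2(OCCO2)C(C3(O)C(OC(C)(C)C)=C(OC(C)(C)C)C3=O)=C[C@@]1(C)CCC(=O)OC | intermediate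
16 | methyl 3-[(8R,9S)-6-[2,3-di-tert-butoxy-4-oxo-1-(trimethylsilyloxy)cyclobut-2-en-1-yl]-8-methyl-9-(prop-1-en-2-yl)-1,4-dioxaspiro[4.5]dec-6-en-8-yl]propanoate (C14 epimers) | C=C(C)[C@@H]1CC2(OCCO2)C(C3(O[Si](C)(C)C)C(OC(C)(C)C)=C(OC(C)(C)C)C3=O)=C[C@@]1(C)CCC(=O)OC | intermediate
17 | methyl 3-[(8R,9S)-6-[2,3-di-tert-butoxy-4-hydroxy-4-(propan-2-yl)-1-(trimethylsilyloxy)cyclobut-2-en-1-yl]-8-methyl-9-(prop-1-en-2-yl)-1,4-dioxaspiro[4.5]dec-6-en-8-yl]propanoate (present as its alkoxide; diastereomer mixture) | C=C(C)[C@@H]1CC2(OCCO2)C(C3(O[Si](C)(C)C)C(OC(C)(C)C)=C(OC(C)(C)C)C3(O)C(C)C)=C[C@@]1(C)CCC(=O)OC | intermediate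
18 | methyl 3-[(8R,9S)-6-[3-tert-butoxy-4-oxo-2-(propan-2-yl)-1-(trimethylsilyloxy)cyclobut-2-en-1-yl]-8-methyl-9-(prop-1-en-2-yl)-1,4-dioxaspiro[4.5]dec-6-en-8-yl]propanoate (C14 epimers) | C=C(C)[C@@H]1CC2(OCCO2)C(C3(O[Si](C)(C)C)C(C(C)C)=C(OC(C)(C)C)C3=O)=C[C@@]1(C)CCC(=O)OC | intermediate
19 | methyl 3-[(8R,9S)-6-[(1E)-3-tert-butoxy-4-oxo-2-(propan-2-yl)-1-(trimethylsilyloxy)buta-1,3-dien-1-yl]-8-methyl-9-(prop-1-en-2-yl)-1,4-dioxaspiro[4.5]dec-6-en-8-yl]propanoate (dienylketene) | C=C(C)[C@@H]1CC2(OCCO2)C(/C(O[Si](C)(C)C)=C(C(C)C)\C(OC(C)(C)C)=C=O)=C[C@@]1(C)CCC(=O)OC | intermediate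
20 | methyl 3-[(1'S,2'S)-7'-tert-butoxy-1'-methyl-8'-oxo-6'-(propan-2-yl)-2'-(prop-1-en-2-yl)-5'-(trimethylsilyloxy)-2',3',8',8a'-tetrahydro-1'H-spiro[1,3-dioxolane-2,4'-naphthalen]-1'-yl]propanoate (C8a' epimers) | C=C(C)[C@@H]1CC2(OCCO2)C3=C(O[Si](C)(C)C)C(C(C)C)=C(OC(C)(C)C)C(=O)C3[C@@]1(C)CCC(=O)OC | intermediate
21 | methyl 3-[(1'S,2'S)-7'-tert-butoxy-8'-hydroxy-1'-methyl-6'-(propan-2-yl)-2'-(prop-1-en-2-yl)-5'-(trimethylsilyloxy)-2',3'-dihydro-1'H-spiro[1,3-dioxolane-2,4'-naphthalen]-1'-yl]propanoate | C=C(C)[C@@H]1CC2(OCCO2)c3c(O[Si](C)(C)C)c(C(C)C)c(OC(C)(C)C)c(O)c3[C@@]1(C)CCC(=O)OC | intermediate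
22 | methyl 3-[(1S,2S)-7-tert-butoxy-5,8-dihydroxy-1-methyl-4-oxo-6-(propan-2-yl)-2-(prop-1-en-2-yl)-1,2,3,4-tetrahydronaphthalen-1-yl]propanoate | C=C(C)[C@@H]1CC(=O)c2c(O)c(C(C)C)c(OC(C)(C)C)c(O)c2[C@@]1(C)CCC(=O)OC | intermediate
23 | methyl 3-[(1S,2S)-7-tert-butoxy-1-methyl-4,5,8-trioxo-6-(propan-2-yl)-2-(prop-1-en-2-yl)-1,2,3,4,5,8-hexahydronaphthalen-1-yl]propanoate | C=C(C)[C@@H]1CC(=O)C2=C(C(=O)C(OC(C)(C)C)=C(C(C)C)C2=O)[C@@]1(C)CCC(=O)OC | intermediate
24 | methyl 3-[(1S,2S)-7-hydroxy-1-methyl-4,5,8-trioxo-6-(propan-2-yl)-2-(prop-1-en-2-yl)-1,2,3,4,5,8-hexahydronaphthalen-1-yl]propanoate | C=C(C)[C@@H]1CC(=O)C2=C(C(=O)C(O)=C(C(C)C)C2=O)[C@@]1(C)CCC(=O)OC | target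

Total step count: 10
Longest linear sequence: 10 steps (from propanal 1 to 24)

Steps most likely to fail

Step 4. The methyl and propanoate faces of dienone 8 differ little in size, so facial discrimination may be weak and the C10 epimer may form in quantity (each epimer still enantioenriched); a second addition to the product enone could also consume material. The fallback builds the quaternary centre by enolate alkylation anti to an isopropenyl group already in place. It sets out from methyl acrylate 2 and returns at enone 10. Copper-catalysed asymmetric conjugate addition of isopropenylmagnesium bromide to commercial 2-methylcyclohex-2-enone (CuBr·SMe2, chiral ferrocenyl diphosphine, Me3SiCl, −78 °C) would give the silyl enol ether trimethyl{[(3S)-2-methyl-3-(prop-1-en-2-yl)cyclohex-1-en-1-yl]oxy}silane F1. MeLi regenerates the enolate, which should add to 2 trans to the isopropenyl group to give methyl 3-[(1S,6S)-1-methyl-2-oxo-6-(prop-1-en-2-yl)cyclohexyl]propanoate F2. IBX dehydrogenation (only C8 carries α-hydrogens) would give methyl 3-[(1S,6S)-1-methyl-2-oxo-6-(prop-1-en-2-yl)cyclohex-3-en-1-yl]propanoate F3, and nucleophilic epoxidation (t-BuOOH, DBU) methyl 3-[(3S,4S)-3-methyl-2-oxo-4-(prop-1-en-2-yl)-7-oxabicyclo[4.1.0]heptan-3-yl]propanoate F4. Wharton transposition (N2H4·H2O, AcOH) moves the oxygen to C7 and the alkene to C8=C9, giving methyl 3-[(1R,6S)-4-hydroxy-1-methyl-6-(prop-1-en-2-yl)cyclohex-2-en-1-yl]propanoate F5, which MnO2 oxidises to 10.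

Step 8. The secondary alkyl nucleophile may add slowly to the congested cyclobutenone carbonyl, so that attack on the methyl ester or migration of the silyl group in the adduct competes, and the ionisation may then be misdirected. The fallback transposes with hydride instead of isopropyl and installs isopropyl last by radical alkylation. It sets out from 16 and returns at the target 24. LiAlH(Ot-Bu)3 (THF, −78 → −30 °C) followed by (CF3CO)2O/pyridine would give methyl 3-[(8R,9S)-6-[3-tert-butoxy-4-oxo-1-(trimethylsilyloxy)cyclobut-2-en-1-yl]-8-methyl-9-(prop-1-en-2-yl)-1,4-dioxaspiro[4.5]dec-6-en-8-yl]propanoate F6. The same thermolysis (toluene, 110 °C) should give methyl 3-[(1'S,2'S)-7'-tert-butoxy-8'-hydroxy-1'-methyl-2'-(prop-1-en-2-yl)-5'-(trimethylsilyloxy)-2',3'-dihydro-1'H-spiro[1,3-dioxolane-2,4'-naphthalen]-1'-yl]propanoate F7, still closing ring C through C9–C11. Aqueous HCl then FeCl3 would give methyl 3-[(1S,2S)-7-hydroxy-1-methyl-4,5,8-trioxo-2-(prop-1-en-2-yl)-1,2,3,4,5,8-hexahydronaphthalen-1-yl]propanoate F8. Decarboxylative radical alkylation with isobutyric acid (AgNO3 cat., (NH4)2S2O8, MeCN/H2O, 65 °C) at C13, the only free quinone position, leads to 24.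

Step 7. Iodine–magnesium exchange at the unactivated alkenyl iodide may be slower than attack of the exchange reagent on the ester, and silylation of the hindered magnesium alkoxide may stay incomplete. The fallback masks the ester as its lithium carboxylate and uses the more reactive alkenyllithium. It sets out from 12 and returns at 16. LiOH (THF/H2O) would give 3-[(8S,9S)-6-iodo-8-methyl-9-(prop-1-en-2-yl)-1,4-dioxaspiro[4.5]dec-6-en-8-yl]propanoic acid F9. Deprotonation (n-BuLi) and iodine–lithium exchange (t-BuLi, THF, −90 °C), addition to 13, Me3SiCl quench and aqueous work-up should give 3-[(8R,9S)-6-[2,3-di-tert-butoxy-4-oxo-1-(trimethylsilyloxy)cyclobut-2-en-1-yl]-8-methyl-9-(prop-1-en-2-yl)-1,4-dioxaspiro[4.5]dec-6-en-8-yl]propanoic acid F10, which Me3SiCHN2 (MeOH/toluene) esterifies to 16.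

Further compounds
F1 | step 4 | trimethyl{[(3S)-2-methyl-3-(prop-1-en-2-yl)cyclohex-1-en-1-yl]oxy}silane | C=C(C)[C@@H]1CCCC(O[Si](C)(C)C)=C1C
F2 | step 4 | methyl 3-[(1S,6S)-1-methyl-2-oxo-6-(prop-1-en-2-yl)cyclohexyl]propanoate | C=C(C)[C@@H]1CCCC(=O)[C@@]1(C)CCC(=O)OC
F3 | step 4 | methyl 3-[(1S,6S)-1-methyl-2-oxo-6-(prop-1-en-2-yl)cyclohex-3-en-1-yl]propanoate | C=C(C)[C@@H]1CC=CC(=O)[C@@]1(C)CCC(=O)OC
F4 | step 4 | methyl 3-[(3S,4S)-3-methyl-2-oxo-4-(prop-1-en-2-yl)-7-oxabicyclo[4.1.0]heptan-3-yl]propanoate (epoxide epimers) | C=C(C)[C@@H]1CC2OC2C(=O)[C@@]1(C)CCC(=O)OC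
F5 | step 4 | methyl 3-[(1R,6S)-4-hydroxy-1-methyl-6-(prop-1-en-2-yl)cyclohex-2-en-1-yl]propanoate (carbinol epimers) | C=C(C)[C@@H]1CC(O)C=C[C@@]1(C)CCC(=O)OC
F6 | step 8 | methyl 3-[(8R,9S)-6-[3-tert-butoxy-4-oxo-1-(trimethylsilyloxy)cyclobut-2-en-1-yl]-8-methyl-9-(prop-1-en-2-yl)-1,4-dioxaspiro[4.5]dec-6-en-8-yl]propanoate | C=C(C)[C@@H]1CC2(OCCO2)C(C3(O[Si](C)(C)C)C=C(OC(C)(C)C)C3=O)=C[C@@]1(C)CCC(=O)OC
F7 | step 8 | methyl 3-[(1'S,2'S)-7'-tert-butoxy-8'-hydroxy-1'-methyl-2'-(prop-1-en-2-yl)-5'-(trimethylsilyloxy)-2',3'-dihydro-1'H-spiro[1,3-dioxolane-2,4'-naphthalen]-1'-yl]propanoate | C=C(C)[C@@H]1CC2(OCCO2)c3c(O[Si](C)(C)C)cc(OC(C)(C)C)c(O)c3[C@@]1(C)CCC(=O)OC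
F8 | step 8 | methyl 3-[(1S,2S)-7-hydroxy-1-methyl-4,5,8-trioxo-2-(prop-1-en-2-yl)-1,2,3,4,5,8-hexahydronaphthalen-1-yl]propanoate | C=C(C)[C@@H]1CC(=O)C2=C(C(=O)C(O)=CC2=O)[C@@]1(C)CCC(=O)OC
F9 | step 7 | 3-[(8S,9S)-6-iodo-8-methyl-9-(prop-1-en-2-yl)-1,4-dioxaspiro[4.5]dec-6-en-8-yl]propanoic acid | C=C(C)[C@@H]1CC2(OCCO2)C(I)=C[C@@]1(C)CCC(=O)O
F10 | step 7 | 3-[(8R,9S)-6-[2,3-di-tert-butoxy-4-oxo-1-(trimethylsilyloxy)cyclobut-2-en-1-yl]-8-methyl-9-(prop-1-en-2-yl)-1,4-dioxaspiro[4.5]dec-6-en-8-yl]propanoic acid | C=C(C)[C@@H]1CC2(OCCO2)C(C3(O[Si](C)(C)C)C(OC(C)(C)C)=C(OC(C)(C)C)C3=O)=C[C@@]1(C)CCC(=O)O
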